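**Numbering used throughout**

1 tiglic aldehyde; 2 4-bromo-3-methoxybenzaldehyde; 3 3,4-cis lactone (C3 epimer, not isolated); 4 lactone; 5 lactol; 6 sulfone; 7 1-bromo-4-iodo-2-methoxybenzene; 8 arylmagnesium chloride (not isolated); 9 diarylzinc (not isolated); 10 dibromide core; 11 bis-boronate (not isolated); 12 bis-phenol; 13 ethyl (S)-lactate; 14 Weinreb amide; 15 (3,4-dimethoxyphenyl)magnesium bromide; 16 hydroxy ketone; 17 tosylate; 18 diketone; 19 manassantin A.

## Analysis of the target

Manassantin A (19) is built around one 2,5-diaryl-3,4-dimethyltetrahydrofuran ring (O1, C2–C5). Each aryl ring is a guaiacyl unit whose para-oxygen carries a 1-(3,4-dimethoxyphenyl)-1-hydroxypropan-2-yl side chain. The ring holds four contiguous stereocentres, (2S,3R,4R,5S): each aryl group is cis to the methyl group next to it, the two methyl groups are trans, and the two aryl groups are therefore trans. Each side chain adds a (1R,2R) pair, the syn (threo) arrangement of carbinol and aryl ether. The molecule is C2-symmetric, so of its eight stereocentres only four are independent, and the ring centres and side-chain centres are too far apart to control each other. Sensitive sites are the two benzylic ring C–O bonds, which lie para to an oxygen donor and can ionise under acid or be hydrogenolysed, the two free benzylic alcohols, and, in any ketone precursor, the hydrogen alpha to carbonyl and aryloxy groups. The difficulty is the cis,trans,cis array: it is not the thermodynamic arrangement, so it must be made under kinetic control and then kept away from conditions that ionise C2 or C5. The strategy rests on the fragment C2(aryl)–C3(CH3)–C4(CH3)–C5: C2 with its aryl group is an aryl aldehyde carbon, and C3, C4 and C5 are the β-carbon, α-carbon and carbonyl carbon of 1, so a homoenolate annulation can deliver three ring centres, including the cis C2/C3 pair, as a γ-lactone.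

## Retrosynthetic reasoning

**19 to 18.** The two carbinol C–H bonds of the side chains are cut first, which leads back to the C2-symmetric diketone 18. The free benzylic alcohols are the most acid-sensitive groups, so they are made last and nothing has to be deprotected after them. In the forward direction hydride must add to each ketone in the Felkin–Anh sense set by the neighbouring (R)-aryloxy centre, which gives the syn pair.

**18 to 12 and 17.** The two O–C(sp3) bonds of the aryl alkyl ethers are cut, not the aryl–O bonds. The alkyl carbon is alpha to a ketone and is an excellent SN2 centre, whereas forging an aryl–O bond to a hindered secondary alcohol would need a metal catalyst on an electron-rich, ortho-substituted arene. The cut gives bis-phenol 12 and two equivalents of tosylate 17. The forward reaction must invert the (S) centre of 17 cleanly and must not enolise the product.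

**17 to 16, 14, 15 and 13.** Tosylate 17 comes from hydroxy ketone 16 by O-sulfonylation. Ketone 16 is cut at the aryl–carbonyl bond into the aryl Grignard reagent 15 and Weinreb amide 14, which is the amide of ethyl (S)-lactate (13). The side-chain centre is thus taken from the chiral pool, in the enantiomer that the inversion step requires.

**12 to 10 through 11.** The two phenolic C–O bonds of 12 are traced back to the C–Br bonds of dibromide 10 by way of bis-boronate 11. Bromine is preferred to a protected oxygen at this position for two reasons. It makes the aryl aldehyde electrophilic enough for the key step. It also denies the benzylic ring C–O bonds the para donor that would let them ionise during the Lewis-acidic steps. The forward conversion must introduce oxygen without exposing para-oxygenated benzylic ethers to hot strong base.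

**10 to 6 and 9.** The C5–aryl bond of 10 is cut with the ring carbon as electrophile (the oxocarbenium ion from sulfone 6) and the arene as nucleophile (diarylzinc 9, from arylmagnesium 8 and bromoiodoarene 7). The opposite polarity, adding 8 to lactone 4 and reducing the hemiketal, was considered and set aside on stereochemical grounds. The oxocarbenium ion is expected to adopt the envelope that keeps both methyl groups pseudo-equatorial, and a nucleophile then enters from the face opposite the C4 methyl and the aryl group on the far carbon. A hydride entering there would leave the new aryl group cis to the existing one, which is the wrong epimer. An aryl nucleophile entering there ends trans to the existing aryl group and cis to its neighbouring methyl, which is the target arrangement. The fourth ring stereocentre is thus set by the three already present.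

**6 to 5 to 4.** Sulfone 6 is the activated form of lactol 5, which is the half-reduced form of lactone 4. These two steps only adjust oxidation level and leaving group at the carbon that becomes C5 of the target ring.

**4 to 1 and 2.** Lactone 4 is cut across the C4–C5 bond and the acyl C2–O1 bond (lactone numbering; C5, C4, C3, C2 of 4 become C2, C3, C4, C5 of the target ring), giving tiglic aldehyde (1) and bromoaldehyde 2. This cut uses two commercial, achiral aldehydes, places every skeletal carbon of the ring in one operation and puts the stereochemical burden on one catalyst. The forward reaction must make the β-carbon of 1 nucleophilic, join it to 2 with aryl and methyl cis and in one absolute sense, and close the lactone. The α-methyl centre may form as either epimer, because the 3,4-cis lactone 3 equilibrates to 4.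

## Alternatives that were turned down

**Alternative 1:** Biomimetic radical-cation dimerisation.
- Disconnection: the C3–C4 bond and both ring C–O bonds, so that the whole ring arises from two molecules of the propenyl neolignan acetate A1 and an oxygen atom from the aqueous medium.
- Forward key step: one-electron oxidation of the (E)-propenylarene A1 gives a radical cation that couples tail to tail with a second alkene; the two benzylic cations are bridged by oxygen to give manassantin A diacetate A2, which is then deacetylated.
- For it: it follows the likely biogenesis, is the shortest and most convergent plan, and carries finished side chains into the key step, so no late etherification or ketone reduction is needed. On step economy it is clearly stronger than the chosen route.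
- Against it: the radical cation of a 4-alkoxy-propenylbenzene has several outlets ([2+2] cyclobutane dimers, attack on the partner's ring, over-oxidation). The tail-to-tail coupling has no reason to favour the trans-dimethyl pair. The trapped benzylic cations are stabilised by para-oxygen, so ring closure is reversible and drifts to aryl/methyl-trans isomers. The only chirality present is in the side chains, beyond an aryl ether spacer, so the ring would form in both absolute senses and A2 would come with its core-enantiomeric diastereomer.
- Comparison: the chosen strategy is longer but puts each ring stereocentre under the control of a catalyst or of a neighbouring centre.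

**Alternative 2:** Two-fold aryl C–O coupling.
- Disconnection: the two aryl–O bonds of the side-chain ethers.
- Forward key step: a copper- or palladium-catalysed C–O coupling joins the secondary hydroxyl of two molecules of the mono-silylated diol A4 to the two C–Br bonds of the dibromide core A3 (the same compound as 10), with retention at carbon, to give the bis-silyl ether A5; fluoride then frees the alcohols.
- For it: both side-chain centres of A4 come from one catalytic asymmetric dihydroxylation and are never again at risk, since no epimerisable ketone and no substrate-controlled reduction appear. On stereochemical security of the side chain it is stronger than the endgame chosen here, and it is one step shorter from the dibromide.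
- Against it: the alkoxide of A4 is secondary and flanked by a methyl and a silyloxybenzyl group, and the aryl bromide is electron-rich and ortho-methoxylated. In this combination β-hydride elimination from the metal alkoxide competes with C–O reductive elimination, and the coupling must succeed twice on one molecule. Hot base invites 1,2-silyl migration between the vicinal oxygens, which would arylate the wrong oxygen. The diol must first be protected selectively at the benzylic oxygen. The plan also presupposes A3 and says nothing about how the ring is made.
- Comparison: the chosen route supplies the dibromide and uses a metal-free SN2 etherification of phenol 12 instead, at the price of one substrate-controlled reduction.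

**Alternative 3:** Double reductive cycloetherification.
- Disconnection: both ring C–O bonds and both benzylic C–H bonds, leading to the C2-symmetric (2R,3R)-diketone A6.
- Forward key step: a silyl triflate and a silane at low temperature reduce one ketone, close the ring to a cyclic oxocarbenium ion and reduce that in turn, aiming at the bis-benzyl ether A7 of the core.
- For it: A6 is quickly reached by oxidative coupling of a propiophenone enolate, one step makes the ring and two stereocentres, and the C2 symmetry halves the problem. To the core it is shorter than the chosen route.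
- Against it: the second hydride is delivered to a ring oxocarbenium ion whose trans methyl groups lie pseudo-equatorial. The inside-attack model sends hydride in anti to the C4 methyl, which is syn to the methyl next to the cationic carbon, so the aryl group there ends trans, not cis, to its neighbouring methyl. The first, acyclic reduction is under weak 1,2-induction only. The 4-benzyloxyaryl groups let the benzylic C–O bonds ionise under the silyl triflate, which funnels material to the all-trans isomer. An enantiopure A6 needs an auxiliary or a resolution, and debenzylation of A7 exposes the benzylic ring C–O bonds to hydrogenolysis.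
- Comparison: the chosen strategy meets the same face preference of the oxocarbenium ion but uses it, by bringing in the aryl group and not hydride as the nucleophile, and keeps the ring aryl groups electron-poor until the ring is complete.

Key step: step 1

Assumption: which antipode of the aminoindanol triazolium catalyst gives the (4R,5S) lactone with this enal cannot be predicted with confidence; the route is written for the antipode that does, and both are commercial.

Assumption: 7 and a THF solution of 15 are treated as catalogue items; 15 can otherwise be made from 4-bromo-1,2-dimethoxybenzene and magnesium.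

## Route

Step 1
Reactants: 1 (E)-2-methylbut-2-enal (tiglic aldehyde); 2 4-bromo-3-methoxybenzaldehyde
Product: 4 (3R,4R,5S)-5-(4-bromo-3-methoxyphenyl)-3,4-dimethyloxolan-2-one, via C3-epimeric lactone 3 (not isolated)
Conditions: (5aR,10bS)-5a,10b-dihydro-2-(2,4,6-trimethylphenyl)-4H,6H-indeno[2,1-b][1,2,4]triazolo[4,3-d][1,4]oxazinium chloride or its (5aS,10bR) antipode (10 mol %), DBU (20 mol %), THF, 23 °C, 1 added over 6 h; then DBU (1 equiv), 50 °C
Reagents that add atoms: none
Why: The carbene adds to the carbonyl group of 1 and proton transfer gives the conjugated enaminol, a homoenolate equivalent, whose β-carbon attacks the aldehyde carbon of 2 to form the C4–C5 bond and both of its stereocentres. The azolium enol so formed is protonated at the α-carbon to the acyl azolium, and the benzylic alkoxide closes the γ-lactone by 5-exo-trig acylation (O1–C2), which releases the catalyst. The closest known reaction type is the carbene-catalysed homoenolate [3+2] annulation of enals with aryl aldehydes, which favours the cis-4,5 lactone; an α,β-dialkyl enal and a useful level of enantioselectivity lie at the edge of its scope. C4 and C5 are controlled in the C–C bond-forming step: the (E)-geometry of 1 and a compact arrangement in which the enaminol O–H activates the aldehyde oxygen place aryl and β-methyl cis, and the aminoindanol backbone with its N-aryl group shields one face of the enaminol and so fixes the absolute sense. C3 is set by protonation and then corrected thermodynamically, since DBU equilibrates the 3,4-cis epimer 3 through the lactone enolate to 4, whose C3 methyl is trans to the C4 methyl and to the aryl group. The step needs cross- over homo-coupling, which the substrates secure: 2, activated by its para bromine, is a far better electrophile than the hindered conjugated carbonyl group of 1, and slow addition of 1 keeps enal self-annulation down. The 4,5-trans lactone, to the extent that it forms, is removed by chromatography, and the enantiomeric purity can be raised by recrystallisation of 4 if it proves crystalline.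

Step 2
Reactants: 4 (3R,4R,5S)-5-(4-bromo-3-methoxyphenyl)-3,4-dimethyloxolan-2-one
Product: 5 (3R,4R,5S)-5-(4-bromo-3-methoxyphenyl)-3,4-dimethyloxolan-2-ol (mixture of anomers)
Conditions: iBu2AlH (1.1 equiv), CH2Cl2, −78 °C; aq. potassium sodium tartrate
Reagents that add atoms: none
Why: Partial reduction of a γ-lactone by iBu2AlH at −78 °C stops at the aluminium hemiacetal, which gives the lactol on work-up; the aryl bromide and the three ring stereocentres are untouched and the anomeric centre is of no consequence.

Step 3
Reactants: 5 (3R,4R,5S)-5-(4-bromo-3-methoxyphenyl)-3,4-dimethyloxolan-2-ol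
Product: 6 (3R,4R,5S)-2-(benzenesulfonyl)-5-(4-bromo-3-methoxyphenyl)-3,4-dimethyloxolane (mixture of anomers)
Conditions: PhSO2H, CaCl2, CH2Cl2, 23 °C
Reagents that add atoms: benzenesulfinic acid, OS(=O)c1ccccc1
Why: Acid-mediated exchange of the anomeric hydroxyl for sulfinate through the oxocarbenium ion, the standard preparation of 2-sulfonyl cyclic ethers. C3 could epimerise through the enol ether but its trans arrangement is the thermodynamic one, and the bromo-methoxy aryl ring does not stabilise a cation at C5, so C5 holds.

Step 4
Reactants: 6 (3R,4R,5S)-2-(benzenesulfonyl)-5-(4-bromo-3-methoxyphenyl)-3,4-dimethyloxolane; 7 1-bromo-4-iodo-2-methoxybenzene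
Product: 10 (2S,3R,4R,5S)-2,5-bis(4-bromo-3-methoxyphenyl)-3,4-dimethyloxolane, via arylmagnesium chloride 8 (not isolated), via diarylzinc 9 (not isolated)
Conditions: 7, iPrMgCl·LiCl, THF, −20 °C; ZnBr2 (0.5 equiv per Mg), 0 °C; then 6, 23 °C
Reagents that add atoms: none
Why: Iodine–magnesium exchange is selective for C–I over C–Br, transmetalation gives the diarylzinc, and the magnesium halide formed ionises the sulfone to the oxocarbenium ion, which the arylzinc captures (arylation of a 2-sulfonyl cyclic ether by an organozinc reagent). The cation adopts the envelope with C4 as flap and both methyl groups pseudo-equatorial; inside attack comes anti to the C4 methyl and the C5 aryl group, so the new aryl group lands trans to the C5 aryl and cis to the C3 methyl, which is the (2S,3R,4R,5S) arrangement.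

Step 5
Reactants: 10 (2S,3R,4R,5S)-2,5-bis(4-bromo-3-methoxyphenyl)-3,4-dimethyloxolane
Product: 12 4,4'-[(2S,3R,4R,5S)-3,4-dimethyloxolane-2,5-diyl]bis(2-methoxyphenol), via bis(pinacol boronate) 11 (not isolated)
Conditions: PdCl2(dppf) (5 mol %), B2pin2, KOAc, 1,4-dioxane, 85 °C; then 30% H2O2, aq. NaOH, THF, 0 °C
Reagents that add atoms: hydrogen peroxide, OO (bis(pinacolato)diboron, CC1(C)OB(OC1(C)C)B2OC(C)(C)C(C)(C)O2, leaves boron only in 11)
Why: Miyaura borylation of both aryl bromides followed by oxidation of the C–B bonds with basic hydrogen peroxide (aryl shift from boron to oxygen) gives the phenols. The sequence avoids hot hydroxide, under which a para-phenoxide could open the benzylic ether through a quinone methide and scramble C2 and C5.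

Step 6
Reactants: 13 ethyl (S)-lactate
Product: 14 (S)-2-hydroxy-N-methoxy-N-methylpropanamide
Conditions: MeNH(OMe)·HCl, iPrMgCl (3 equiv), THF, −20 → 0 °C
Reagents that add atoms: N,O-dimethylhydroxylamine hydrochloride, CNOC.Cl
Why: Aminolysis of the ester by the magnesium amide of N,O-dimethylhydroxylamine (Weinreb amide formation); the stereocentre carries an alkoxide during the reaction and is not enolised.

Step 7
Reactants: 14 (S)-2-hydroxy-N-methoxy-N-methylpropanamide; 15 (3,4-dimethoxyphenyl)magnesium bromide
Product: 16 (S)-1-(3,4-dimethoxyphenyl)-2-hydroxypropan-1-one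
Conditions: 15 (2.5 equiv), THF, 0 °C; aq. NH4Cl
Reagents that add atoms: none
Why: Weinreb ketone synthesis: the first equivalent of 15 deprotonates the hydroxyl and the second adds to give a chelated tetrahedral intermediate that collapses to the ketone only on work-up, so neither over-addition nor enolisation of the α-centre occurs.

Step 8
Reactants: 16 (S)-1-(3,4-dimethoxyphenyl)-2-hydroxypropan-1-one
Product: 17 (S)-1-(3,4-dimethoxyphenyl)-1-oxopropan-2-yl 4-methylbenzenesulfonate
Conditions: TsCl, Et3N, DMAP (cat.), CH2Cl2, 0 °C
Reagents that add atoms: p-toluenesulfonyl chloride, Cc1ccc(cc1)S(=O)(=O)Cl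
Why: Sulfonylation of the secondary alcohol takes place on oxygen with retention at carbon; short contact with the amine at 0 °C keeps the acidic α-hydrogen in place.

Step 9
Reactants: 12 4,4'-[(2S,3R,4R,5S)-3,4-dimethyloxolane-2,5-diyl]bis(2-methoxyphenol); 17 (S)-1-(3,4-dimethoxyphenyl)-1-oxopropan-2-yl 4-methylbenzenesulfonate
Product: 18 (2R)-1-(3,4-dimethoxyphenyl)-2-[4-[(2S,3R,4R,5S)-5-[4-[(2R)-1-(3,4-dimethoxyphenyl)-1-oxopropan-2-yl]oxy-3-methoxyphenyl]-3,4-dimethyloxolan-2-yl]-2-methoxyphenoxy]propan-1-one
Conditions: 17 (2.4 equiv), BEMP (2-tert-butylimino-2-diethylamino-1,3-dimethylperhydro-1,3,2-diazaphosphorine, 2.1 equiv), CH2Cl2, 0 → 23 °C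
Reagents that add atoms: none
Why: Two-fold SN2 displacement of the α-keto tosylate by phenoxide, accelerated by the adjacent carbonyl group, inverts each (S) centre to (R). The phosphazene base is limited to the amount of phenol, so no free base remains to enolise the α-aryloxy ketone.

Step 10
Reactants: 18 the diketone of step 9
Product: 19 manassantin A, (1R,2R)-1-(3,4-dimethoxyphenyl)-2-[4-[(2S,3R,4R,5S)-5-[4-[(1R,2R)-1-(3,4-dimethoxyphenyl)-1-hydroxypropan-2-yl]oxy-3-methoxyphenyl]-3,4-dimethyloxolan-2-yl]-2-methoxyphenoxy]propan-1-ol
Conditions: polymer-bound quaternary ammonium borohydride resin, MeOH, 0 → 23 °C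
Reagents that add atoms: none
Why: Hydride addition under non-chelating conditions follows the polar Felkin–Anh model, with the C–OAr bond anti to the incoming hydride, and should give the syn (threo) carbinol, (1R) next to (2R), at both ketones. The ammonium counter-ion of the resin cannot chelate and so does not open the competing anti pathway.

## Compound list

1 | (E)-2-methylbut-2-enal (tiglic aldehyde) | C/C=C(\C)C=O | starting material
2 | 4-bromo-3-methoxybenzaldehyde | COc1cc(C=O)ccc1Br | starting material
3 | (3S,4R,5S)-5-(4-bromo-3-methoxyphenyl)-3,4-dimethyloxolan-2-one | COc1cc(ccc1Br)[C@H]2OC(=O)[C@@H](C)[C@H]2C | intermediate (not isolated)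
4 | (3R,4R,5S)-5-(4-bromo-3-methoxyphenyl)-3,4-dimethyloxolan-2-one | COc1cc(ccc1Br)[C@H]2OC(=O)[C@H](C)[C@H]2C | intermediate
5 | (3R,4R,5S)-5-(4-bromo-3-methoxyphenyl)-3,4-dimethyloxolan-2-ol, anomeric mixture | COc1cc(ccc1Br)[C@H]2OC(O)[C@H](C)[C@H]2C | intermediate
6 | (3R,4R,5S)-2-(benzenesulfonyl)-5-(4-bromo-3-methoxyphenyl)-3,4-dimethyloxolane, anomeric mixture | COc1cc(ccc1Br)[C@H]2OC(S(=O)(=O)c3ccccc3)[C@H](C)[C@H]2C | intermediate
7 | 1-bromo-4-iodo-2-methoxybenzene | COc1cc(I)ccc1Br | starting material
8 | (4-bromo-3-methoxyphenyl)magnesium chloride (LiCl complex) | COc1cc(ccc1Br)[Mg]Cl | intermediate (not isolated)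
9 | bis(4-bromo-3-methoxyphenyl)zinc | COc1cc(ccc1Br)[Zn]c2ccc(Br)c(OC)c2 | intermediate (not isolated)
10 | (2S,3R,4R,5S)-2,5-bis(4-bromo-3-methoxyphenyl)-3,4-dimethyloxolane | COc1cc(ccc1Br)[C@H]2O[C@H](c3ccc(Br)c(OC)c3)[C@H](C)[C@H]2C | intermediate
11 | (2S,3R,4R,5S)-2,5-bis[3-methoxy-4-(4,4,5,5-tetramethyl-1,3,2-dioxaborolan-2-yl)phenyl]-3,4-dimethyloxolane | COc1cc(ccc1B2OC(C)(C)C(C)(C)O2)[C@H]3O[C@H](c4ccc(B5OC(C)(C)C(C)(C)O5)c(OC)c4)[C@H](C)[C@H]3C | intermediate (not isolated)
12 | 4,4'-[(2S,3R,4R,5S)-3,4-dimethyloxolane-2,5-diyl]bis(2-methoxyphenol) | COc1cc(ccc1O)[C@H]2O[C@H](c3ccc(O)c(OC)c3)[C@H](C)[C@H]2C | intermediate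
13 | ethyl (S)-lactate | C[C@H](O)C(=O)OCC | starting material
14 | (S)-2-hydroxy-N-methoxy-N-methylpropanamide | C[C@H](O)C(=O)N(C)OC | intermediate
15 | (3,4-dimethoxyphenyl)magnesium bromide | COc1ccc([Mg]Br)cc1OC | starting material
16 | (S)-1-(3,4-dimethoxyphenyl)-2-hydroxypropan-1-one | C[C@H](O)C(=O)c1ccc(OC)c(OC)c1 | intermediate
17 | (S)-1-(3,4-dimethoxyphenyl)-1-oxopropan-2-yl 4-methylbenzenesulfonate | C[C@H](OS(=O)(=O)c1ccc(C)cc1)C(=O)c2ccc(OC)c(OC)c2 | intermediate
18 | (2R,2'R)-diketone of step 9 | COc1ccc(cc1OC)C(=O)[C@@H](C)Oc2ccc(cc2OC)[C@H]3O[C@H](c4ccc(O[C@H](C)C(=O)c5ccc(OC)c(OC)c5)c(OC)c4)[C@H](C)[C@H]3C | intermediate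
19 | manassantin A | COc1ccc([C@@H](O)[C@@H](C)Oc2ccc([C@H]3O[C@H](c4ccc(O[C@H](C)[C@H](O)c5ccc(OC)c(OC)c5)c(OC)c4)[C@H](C)[C@H]3C)cc2OC)cc1OC | target

## Step count and least certain steps

Total step count: 10. Longest linear sequence: 7 steps (steps 1–5, 9, 10); the side chain takes 3 steps (6–8) before it joins at step 9.

**Step 1 (key step).**
- What may go wrong: slow generation of the homoenolate from an α-branched aliphatic enal, competing acyl-anion chemistry of 2, and above all weak facial discrimination in the C–C bond-forming step, which would give low enantiomeric purity or a poor cis/trans ratio. A Lewis-acid co-catalyst is the first variable to try.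
- Fallback (sets out from 2, returns at 4): Brown (Z)-crotylboration of 2 with (Z)-crotyldiisopinocampheylborane, from the antipode of B-methoxydiisopinocampheylborane that delivers the syn (1S,2R) product, gives (1S,2R)-1-(4-bromo-3-methoxyphenyl)-2-methylbut-3-en-1-ol F1. Hydroboration of the vinyl group with 9-BBN and oxidative work-up gives (1S,2R)-1-(4-bromo-3-methoxyphenyl)-2-methylbutane-1,4-diol F2. TEMPO with PhI(OAc)2 oxidises the primary alcohol, and the lactol that follows, to (4R,5S)-5-(4-bromo-3-methoxyphenyl)-4-methyloxolan-2-one F3. Methylation of its lithium enolate (LiN(SiMe3)2, MeI, THF, −78 °C) anti to the C4 methyl gives 4.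

**Step 4.**
- What may go wrong: slow aryl transfer from the halogen-bearing diarylzinc, so that the oxocarbenium ion loses a proton or is hydrolysed back towards 5, and incomplete facial selectivity at the cationic carbon.
- Fallback (sets out from 6, returns at 12): a more electron-rich nucleophile is used. Commercial 1-(benzyloxy)-4-bromo-2-methoxybenzene and magnesium give [4-(benzyloxy)-3-methoxyphenyl]magnesium bromide F4, and ZnBr2 converts it into bis[4-(benzyloxy)-3-methoxyphenyl]zinc F5. This adds to 6 as in step 4 to give (2S,3R,4R,5S)-2-[4-(benzyloxy)-3-methoxyphenyl]-5-(4-bromo-3-methoxyphenyl)-3,4-dimethyloxolane F6. The remaining bromide is converted as in step 5, through 2-{4-[(2S,3R,4R,5S)-5-(4-(benzyloxy)-3-methoxyphenyl)-3,4-dimethyloxolan-2-yl]-2-methoxyphenyl}-4,4,5,5-tetramethyl-1,3,2-dioxaborolane F7, into 4-[(2S,3R,4R,5S)-5-(4-(benzyloxy)-3-methoxyphenyl)-3,4-dimethyloxolan-2-yl]-2-methoxyphenol F8. Hydrogenolysis of the benzyl ether (H2, Pd/C, EtOAc) gives 12.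

**Step 9.**
- What may go wrong: enolisation of the α-aryloxy ketone or of 17 by phenoxide, which would erode the (R) centres; loss of sulfonate from 17 by E2 followed by conjugate addition; and incomplete second alkylation.
- Fallback (sets out from 12 and 13, returns at 18): Mitsunobu etherification of 12 with two equivalents of 13 (PPh3, diisopropyl azodicarboxylate, THF) is a neutral condensation with inversion at a far less acidic centre. It gives diethyl (2R,2'R)-2,2'-{[(2S,3R,4R,5S)-3,4-dimethyloxolane-2,5-diyl]bis[(2-methoxy-4,1-phenylene)oxy]}dipropanoate F9. The ester groups are converted as in step 6 into (2R,2'R)-2,2'-{[(2S,3R,4R,5S)-3,4-dimethyloxolane-2,5-diyl]bis[(2-methoxy-4,1-phenylene)oxy]}bis(N-methoxy-N-methylpropanamide) F10, and 15 then gives 18 as in step 7.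

**Step 10.**
- What may go wrong: poor facial selectivity at one or both carbonyl groups, through a weak Felkin preference or chelation by adventitious cations. The resulting anti carbinols would be hard to separate because the molecule has two such sites.
- Fallback (sets out from 18, returns at 19): the carbinol centres are set by a catalyst instead of by the neighbouring centre. Corey–Bakshi–Shibata reduction with the (R)-B-methyl oxazaborolidine and BH3·SMe2 in toluene at −20 °C uses the antipode that, with the aryl ring as the large group, delivers hydride to the face leading to (1R); the Felkin preference then only has to reinforce the reagent. No new compound is involved.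

## Further compounds

F1 | step 1 | (1S,2R)-1-(4-bromo-3-methoxyphenyl)-2-methylbut-3-en-1-ol | COc1cc(ccc1Br)[C@@H](O)[C@H](C)C=C
F2 | step 1 | (1S,2R)-1-(4-bromo-3-methoxyphenyl)-2-methylbutane-1,4-diol | COc1cc(ccc1Br)[C@@H](O)[C@H](C)CCO
F3 | step 1 | (4R,5S)-5-(4-bromo-3-methoxyphenyl)-4-methyloxolan-2-one | COc1cc(ccc1Br)[C@H]2OC(=O)C[C@H]2C
F4 | step 4 | [4-(benzyloxy)-3-methoxyphenyl]magnesium bromide | COc1cc([Mg]Br)ccc1OCc2ccccc2
F5 | step 4 | bis[4-(benzyloxy)-3-methoxyphenyl]zinc | COc1cc(ccc1OCc2ccccc2)[Zn]c3ccc(OCc4ccccc4)c(OC)c3
F6 | step 4 | (2S,3R,4R,5S)-2-[4-(benzyloxy)-3-methoxyphenyl]-5-(4-bromo-3-methoxyphenyl)-3,4-dimethyloxolane | COc1cc(ccc1Br)[C@H]2O[C@H](c3ccc(OCc4ccccc4)c(OC)c3)[C@H](C)[C@H]2C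
F7 | step 4 | 2-{4-[(2S,3R,4R,5S)-5-(4-(benzyloxy)-3-methoxyphenyl)-3,4-dimethyloxolan-2-yl]-2-methoxyphenyl}-4,4,5,5-tetramethyl-1,3,2-dioxaborolane | COc1cc(ccc1B2OC(C)(C)C(C)(C)O2)[C@H]3O[C@H](c4ccc(OCc5ccccc5)c(OC)c4)[C@H](C)[C@H]3C
F8 | step 4 | 4-[(2S,3R,4R,5S)-5-(4-(benzyloxy)-3-methoxyphenyl)-3,4-dimethyloxolan-2-yl]-2-methoxyphenol | COc1cc(ccc1O)[C@H]2O[C@H](c3ccc(OCc4ccccc4)c(OC)c3)[C@H](C)[C@H]2C
F9 | step 9 | diethyl (2R,2'R)-2,2'-{[(2S,3R,4R,5S)-3,4-dimethyloxolane-2,5-diyl]bis[(2-methoxy-4,1-phenylene)oxy]}dipropanoate | CCOC(=O)[C@@H](C)Oc1ccc(cc1OC)[C@H]2O[C@H](c3ccc(O[C@H](C)C(=O)OCC)c(OC)c3)[C@H](C)[C@H]2C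
F10 | step 9 | (2R,2'R)-2,2'-{[(2S,3R,4R,5S)-3,4-dimethyloxolane-2,5-diyl]bis[(2-methoxy-4,1-phenylene)oxy]}bis(N-methoxy-N-methylpropanamide) | CON(C)C(=O)[C@@H](C)Oc1ccc(cc1OC)[C@H]2O[C@H](c3ccc(O[C@H](C)C(=O)N(C)OC)c(OC)c3)[C@H](C)[C@H]2C
F0 | step 10 | none | none
A1 | alternative 1 | (1R,2R)-1-(3,4-dimethoxyphenyl)-2-{2-methoxy-4-[(E)-prop-1-en-1-yl]phenoxy}propyl acetate | COc1ccc([C@@H](OC(C)=O)[C@@H](C)Oc2ccc(/C=C/C)cc2OC)cc1OC
A2 | alternative 1 | manassantin A diacetate | COc1ccc([C@@H](OC(C)=O)[C@@H](C)Oc2ccc([C@H]3O[C@H](c4ccc(O[C@H](C)[C@H](OC(C)=O)c5ccc(OC)c(OC)c5)c(OC)c4)[C@H](C)[C@H]3C)cc2OC)cc1OC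
A3 | alternative 2 | (2S,3R,4R,5S)-2,5-bis(4-bromo-3-methoxyphenyl)-3,4-dimethyloxolane (identical with 10) | COc1cc(ccc1Br)[C@H]2O[C@H](c3ccc(Br)c(OC)c3)[C@H](C)[C@H]2C
A4 | alternative 2 | (1R,2R)-1-[(tert-butyldimethylsilyl)oxy]-1-(3,4-dimethoxyphenyl)propan-2-ol | COc1ccc([C@@H](O[Si](C)(C)C(C)(C)C)[C@@H](C)O)cc1OC
A5 | alternative 2 | manassantin A bis(tert-butyldimethylsilyl) ether | COc1ccc([C@@H](O[Si](C)(C)C(C)(C)C)[C@@H](C)Oc2ccc([C@H]3O[C@H](c4ccc(O[C@H](C)[C@H](O[Si](C)(C)C(C)(C)C)c5ccc(OC)c(OC)c5)c(OC)c4)[C@H](C)[C@H]3C)cc2OC)cc1OC
A6 | alternative 3 | (2R,3R)-1,4-bis[4-(benzyloxy)-3-methoxyphenyl]-2,3-dimethylbutane-1,4-dione | COc1cc(ccc1OCc2ccccc2)C(=O)[C@H](C)[C@@H](C)C(=O)c3ccc(OCc4ccccc4)c(OC)c3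
A7 | alternative 3 | (2S,3R,4R,5S)-2,5-bis[4-(benzyloxy)-3-methoxyphenyl]-3,4-dimethyltetrahydrofuran | COc1cc(ccc1OCc2ccccc2)[C@H]3O[C@H](c4ccc(OCc5ccccc5)c(OC)c4)[C@H](C)[C@H]3C
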